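## Retrosynthetic overview

1. Target ⇐ desilylation and C16 α-methylenation of a 14-hydroxy-15-ketone; the ketone comes from ozonolysis of a 15-methylidene group, and C14 is set by retro-aldol/aldol equilibration.
2. Ring D (bicyclo[3.2.1]octane) ⇐ Mn(III) 5-exo-dig radical closure of C8 onto a C13 propargyl group in a spiro β-keto-δ-lactone.
3. Key C9–C10 bond and the lactone ⇐ titanocene-electrocatalytic epoxide-opening Giese addition of a ring-A spiro-epoxide to a ring-C 2-methoxycarbonyl-cyclohexenone, then lactonisation.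
4. Ring A epoxide ⇐ methyl (S)-glycidate (C1), via SnCl4 cation–olefin cyclisation and a bridged lactone that fixes C5.
5. Ring C enone ⇐ L-glutamic-acid-derived trityl lactone (C11), via trans propargylation (C13) and selenolate Michael–Dieckmann closure. Ring order: A and C separately, lactone on coupling, D last.

Assumption: methyl (S)-glycidate and (S)-5-(trityloxymethyl)-γ-butyrolactone are taken as commercial; C-labels follow ent-kaurane numbering; freely epimerising or inconsequential centres (β-dicarbonyl CH, C–Se, spiro-epoxide carbon, tertiary carbinol of F1–F4) are left undefined in the SMILES.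

## Route

Step 1
Reactants: 1 methyl (2S)-oxirane-2-carboxylate
Product: 2 methyl (2S)-2-hydroxy-5-methylhex-4-enoate
Conditions: Me2C=CHMgBr (1.3 equiv), CuI (10 mol %), THF, –40 °C
Reagents that add atoms: (2-methylprop-1-en-1-yl)magnesium bromide, CC(C)=C[Mg]Br
Why: Copper-catalysed Grignard SN2 opening of the glycidate at the unsubstituted C3 leaves the C–O stereocentre untouched, so the future C1 carbinol is bought with the starting material.

Step 2
Reactants: 2 methyl (2S)-2-hydroxy-5-methylhex-4-enoate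
Product: 3 methyl (4S)-4-hydroxy-7-methyl-3-oxooct-6-enoate
Conditions: MeOAc, LDA (3.2 equiv each), THF, –78 → –40 °C; AcOH quench at –78 °C
Reagents that add atoms: methyl acetate, CC(=O)OC
Why: Crossed Claisen condensation of excess lithium methyl acetate enolate with the ester (hydroxyl carried as its lithium alkoxide) gives the β-keto ester without touching the carbinol centre.

Step 3
Reactants: 3 methyl (4S)-4-hydroxy-7-methyl-3-oxooct-6-enoate
Product: 4 methyl (4S)-4-acetoxy-7-methyl-3-oxooct-6-enoate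
Conditions: Ac2O, pyridine, DMAP (cat.), CH2Cl2, 0 °C
Reagents that add atoms: acetic anhydride, CC(=O)OC(C)=O
Why: O-Acetylation masks the hydroxyl so that it cannot trap the tertiary cation as a tetrahydrofuran in the next step.

Step 4
Reactants: 4 methyl (4S)-4-acetoxy-7-methyl-3-oxooct-6-enoate
Product: 7 (1R,5S)-2,2-dimethyl-6-oxabicyclo[3.2.1]octane-7,8-dione, via cyclic acetoxy keto ester 5 (not isolated), via cyclic hydroxy keto ester 6 (not isolated)
Conditions: SnCl4 (2.2 equiv), CH2Cl2, 0 °C → rt; then MeOH, 40 °C; then PhMe, 90 °C (–MeOH)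
Reagents that add atoms: none
Why: SnCl4-promoted β-keto ester enol–olefin (cation–olefin) cyclisation closes ring A, and after acid methanolysis of the acetate only the cis-1,3 hydroxy ester can lactonise, so the epimerisable β-keto ester carbon is funnelled into the bridged lactone with C5 cis to the C1 oxygen.

Step 5
Reactants: 7 (1R,5S)-2,2-dimethyl-6-oxabicyclo[3.2.1]octane-7,8-dione
Product: 8 (1R,5S)-2,2-dimethyl-8-methylidene-6-oxabicyclo[3.2.1]octan-7-one
Conditions: Ph3PCH3Br, KOtBu, THF, 0 °C → rt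
Reagents that add atoms: methylidenetriphenylphosphorane, C=P(c1ccccc1)(c1ccccc1)c1ccccc1 (from methyltriphenylphosphonium bromide, C[P+](c1ccccc1)(c1ccccc1)c1ccccc1.[Br-])
Why: Wittig methylenation of the strained, non-enolisable bridging ketone installs the C10=C20 alkene without risk to either bridgehead stereocentre.

Step 6
Reactants: 8 (1R,5S)-2,2-dimethyl-8-methylidene-6-oxabicyclo[3.2.1]octan-7-one
Product: 9 (1S,3R)-3-(hydroxymethyl)-4,4-dimethyl-2-methylidenecyclohexan-1-ol
Conditions: LiAlH4, THF, 0 °C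
Reagents that add atoms: none
Why: Hydride reduction of the lactone releases the cis-1,3 diol (C1–OH and C5–CH2OH) with both stereocentres unchanged.

Step 7
Reactants: 9 (1S,3R)-3-(hydroxymethyl)-4,4-dimethyl-2-methylidenecyclohexan-1-ol
Product: 11 (1S,3R)-3-[(tert-butyldimethylsilyloxy)methyl]-4,4-dimethyl-2-methylidenecyclohexyl acetate, via mono-TBS ether 10 (not isolated)
Conditions: TBSCl (1.05 equiv), imidazole, CH2Cl2, –20 °C; then Ac2O, Et3N, DMAP, rt
Reagents that add atoms: tert-butyldimethylsilyl chloride, CC(C)(C)[Si](C)(C)Cl; acetic anhydride, CC(=O)OC(C)=O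
Why: Selective silylation of the primary alcohol followed by acetylation of the remaining secondary alcohol in the same flask installs the C1 acetate of the target and an orthogonal C6 protecting group.

Step 8
Reactants: 11 (1S,3R)-3-[(tert-butyldimethylsilyloxy)methyl]-4,4-dimethyl-2-methylidenecyclohexyl acetate
Product: 12 (4S,8S)-8-[(tert-butyldimethylsilyloxy)methyl]-7,7-dimethyl-1-oxaspiro[2.5]octan-4-yl acetate (C3 epimers)
Conditions: mCPBA, NaHCO3, CH2Cl2, 0 °C
Reagents that add atoms: 3-chloroperoxybenzoic acid, OOC(=O)c1cccc(Cl)c1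
Why: Prilezhaev epoxidation gives the spiro-epoxide radical precursor, whose spiro configuration is irrelevant because that carbon becomes a planar radical.

Step 9
Reactants: 13 (5S)-5-[(trityloxy)methyl]oxolan-2-one
Product: 14 (3R,5S)-3-(prop-2-yn-1-yl)-5-[(trityloxy)methyl]oxolan-2-one
Conditions: LDA, THF, –78 °C; propargyl bromide, –78 → –40 °C
Reagents that add atoms: propargyl bromide, C#CCBr
Why: Alkylation of the lithium lactone enolate occurs anti to the bulky γ-trityloxymethyl group, giving the trans-3,5 lactone and thus C13 under control of the bought C11 centre.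

Step 10
Reactants: 14 (3R,5S)-3-(prop-2-yn-1-yl)-5-[(trityloxy)methyl]oxolan-2-one
Product: 15 (3R,5S)-5-(hydroxymethyl)-3-(prop-2-yn-1-yl)oxolan-2-one
Conditions: TsOH·H2O (cat.), MeOH/CH2Cl2, rt
Reagents that add atoms: none
Why: Acid-catalysed SN1 solvolysis of the trityl ether frees the primary alcohol and leaves lactone and alkyne intact.

Step 11
Reactants: 15 (3R,5S)-5-(hydroxymethyl)-3-(prop-2-yn-1-yl)oxolan-2-one
Product: 17 methyl (2E)-3-[(2S,4R)-5-oxo-4-(prop-2-yn-1-yl)oxolan-2-yl]prop-2-enoate, via lactone aldehyde 16 (not isolated)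
Conditions: Dess–Martin periodinane, NaHCO3, CH2Cl2, 0 °C → rt; then Ph3P=CHCO2Me, rt
Reagents that add atoms: methyl (triphenylphosphoranylidene)acetate, COC(=O)C=P(c1ccccc1)(c1ccccc1)c1ccccc1
Why: Dess–Martin oxidation and in situ Wittig olefination with the stabilised ylide give the enoate without isolating the epimerisable α-acyloxy aldehyde.

Step 12
Reactants: 17 methyl (2E)-3-[(2S,4R)-5-oxo-4-(prop-2-yn-1-yl)oxolan-2-yl]prop-2-enoate
Product: 19 methyl (3R,5S)-5-(tert-butyldimethylsilyloxy)-2-oxo-6-(phenylselanyl)-3-(prop-2-yn-1-yl)cyclohexane-1-carboxylate (C1/C6 epimers), via hydroxy selenide 18 (not isolated)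
Conditions: (PhSe)2, LiBHEt3, THF, 0 °C; add 17, –78 → 0 °C; then TBSCl, imidazole, DMF, rt
Reagents that add atoms: lithium benzeneselenolate, [Li+].[Se-]c1ccccc1 (from diphenyl diselenide, c1ccccc1[Se][Se]c1ccccc1); tert-butyldimethylsilyl chloride, CC(C)(C)[Si](C)(C)Cl
Why: Selenolate conjugate addition generates the ester enolate, which acylates on the lactone carbonyl (tandem Michael–Dieckmann) to close ring C as the enolisable β-keto ester, and the liberated C11 hydroxyl is silylated in the same flask, with C11 untouched and C13 in its more stable cis (diequatorial) arrangement.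

Step 13
Reactants: 19 methyl (3R,5S)-5-(tert-butyldimethylsilyloxy)-2-oxo-6-(phenylselanyl)-3-(prop-2-yn-1-yl)cyclohexane-1-carboxylate
Product: 20 methyl (3S,5R)-3-(tert-butyldimethylsilyloxy)-6-oxo-5-(prop-2-yn-1-yl)cyclohex-1-ene-1-carboxylate
Conditions: H2O2 (30 %), pyridine, CH2Cl2, 0 °C; used at once
Reagents that add atoms: none
Why: Selenide oxidation and syn-selenoxide elimination toward the acidic C8–H and away from the oxygen-bearing C11 unmask the doubly activated C8=C9 acceptor.

Step 14
Reactants: 12 (4S,8S)-8-[(tert-butyldimethylsilyloxy)methyl]-7,7-dimethyl-1-oxaspiro[2.5]octan-4-yl acetate (1.3 equiv), 20 methyl (3S,5R)-3-(tert-butyldimethylsilyloxy)-6-oxo-5-(prop-2-yn-1-yl)cyclohex-1-ene-1-carboxylate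
Product: 22 spiro β-keto δ-lactone (ring C cyclohexanone fused to the C7–O–C20 lactone; ring A spiro at C10), via hydroxy keto ester 21 (not isolated)
Conditions: Cp2TiCl2 (20 mol %), 2,4,6-collidine·HCl (2.5 equiv), n-Bu4NPF6, THF, undivided cell, Zn anode, graphite-felt cathode, 3 mA, 2.2 F/mol, rt; then DMAP (0.3 equiv), PhMe, 90 °C
Reagents that add atoms: none
Why: Proposed new method: cathodically regenerated Cp2Ti(III)Cl opens the epoxide to the β-titanoxy tertiary C10 radical, which adds to C9 of the alkylidene β-keto ester anti to the C11 silyloxy group and on the ring-A face opposite the axial C4 methyl and the cis C1/C5 substituents (setting C9 and C10), the β-dicarbonyl radical is then reduced to the titanium enolate and protonated by collidinium, and DMAP-mediated transesterification by the freed C20 hydroxyl closes the δ-lactone; the closest known chemistry is the Nugent–RajanBabu/Gansäuer titanocene(III) epoxide–acrylate Giese addition with spirolactonisation, extended here to electrochemical turnover and to a β-substituted cyclic acceptor that forges a quaternary–tertiary bond.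

Step 15
Reactants: 22 spiro β-keto δ-lactone
Product: 23 14-oxo-15-methylidene bicyclo[3.2.1]octane lactone (rings A, lactone, C and D complete)
Conditions: Mn(OAc)3·2H2O (2.2 equiv), degassed EtOH, 50 °C
Reagents that add atoms: none
Why: Snider-type Mn(III) oxidative radical cyclisation generates the C8 radical of the β-keto lactone, which closes 5-exo-dig onto the axial propargyl group (vinyl radical quenched by ethanol), so C8 is set by the cis bridging geometry dictated by C13.

Step 16
Reactants: 23 14-oxo-15-methylidene bicyclo[3.2.1]octane lactone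
Product: 24 (14S)-14-hydroxy-15-methylidene lactone (14-epi alcohol)
Conditions: NaBH4, CeCl3·7H2O, MeOH/THF, –40 °C
Reagents that add atoms: none
Why: Luche-type borohydride reduction of the bridging ketone should occur from the open face syn to the C15–C16 bridge because the other face is blocked by axial C10, which is expected to give the 14-epi alcohol that is corrected in the next step.

Step 17
Reactants: 24 (14S)-14-hydroxy-15-methylidene lactone
Product: 26 (14R)-14-hydroxy-15-oxo lactone, via 14-epi hydroxy ketone 25 (not isolated)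
Conditions: O3, CH2Cl2, –78 °C; PPh3; then DBU (0.3 equiv), 0 °C → rt
Reagents that add atoms: ozone, [O-][O+]=O
Why: Ozonolysis converts the exocyclic alkene into the C15 ketone, and the resulting β-hydroxy ketone is equilibrated by base through retro-aldol/aldol reaction across C8–C14 to the thermodynamically preferred (14R)-alcohol, which avoids the 1,3-diaxial clash with C10 and is hydrogen-bonded to the C15 carbonyl.

Step 18
Reactants: 26 (14R)-14-hydroxy-15-oxo lactone
Product: 27 6,11-bis-O-TBS ether of the target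
Conditions: (CH2O)n, N-methylanilinium trifluoroacetate, THF, 65 °C
Reagents that add atoms: paraformaldehyde (formaldehyde), C=O
Why: Mannich-type α-methylenation (Gras conditions) can only occur at C16 because C8 is quaternary, giving the exocyclic enone without strong base.

Step 19
Reactants: 27 6,11-bis-O-TBS ether of the target
Product: 28 CNP0225182.1 (target)
Conditions: HF·pyridine, THF/pyridine, 0 °C → rt
Reagents that add atoms: none
Why: Fluoride-mediated cleavage of both silyl ethers under buffered conditions leaves the acetate, lactone and enone untouched.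

## Compound list

1 | methyl (2S)-oxirane-2-carboxylate | COC(=O)[C@@H]1CO1 | starting material
2 | methyl (2S)-2-hydroxy-5-methylhex-4-enoate | COC(=O)[C@@H](O)CC=C(C)C | intermediate
3 | methyl (4S)-4-hydroxy-7-methyl-3-oxooct-6-enoate | COC(=O)CC(=O)[C@@H](O)CC=C(C)C | intermediate
4 | methyl (4S)-4-acetoxy-7-methyl-3-oxooct-6-enoate | COC(=O)CC(=O)[C@@H](OC(C)=O)CC=C(C)C | intermediate
5 | methyl (5S)-5-acetoxy-2,2-dimethyl-6-oxocyclohexane-1-carboxylate (C1 epimers) | O=C1[C@@H](OC(C)=O)CCC(C)(C)C1C(=O)OC | intermediate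
6 | methyl (5S)-5-hydroxy-2,2-dimethyl-6-oxocyclohexane-1-carboxylate (C1 epimers) | O=C1[C@@H](O)CCC(C)(C)C1C(=O)OC | intermediate
7 | (1R,5S)-2,2-dimethyl-6-oxabicyclo[3.2.1]octane-7,8-dione | O=C1[C@@H]2CCC(C)(C)[C@H]1C(=O)O2 | intermediate
8 | (1R,5S)-2,2-dimethyl-8-methylidene-6-oxabicyclo[3.2.1]octan-7-one | C=C1[C@@H]2CCC(C)(C)[C@H]1C(=O)O2 | intermediate
9 | (1S,3R)-3-(hydroxymethyl)-4,4-dimethyl-2-methylidenecyclohexan-1-ol | C=C1[C@@H](O)CCC(C)(C)[C@H]1CO | intermediate
10 | (1S,3R)-3-[(tert-butyldimethylsilyloxy)methyl]-4,4-dimethyl-2-methylidenecyclohexan-1-ol | C=C1[C@@H](O)CCC(C)(C)[C@H]1CO[Si](C)(C)C(C)(C)C | intermediate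
11 | (1S,3R)-3-[(tert-butyldimethylsilyloxy)methyl]-4,4-dimethyl-2-methylidenecyclohexyl acetate | C=C1[C@@H](OC(C)=O)CCC(C)(C)[C@H]1CO[Si](C)(C)C(C)(C)C | intermediate
12 | (4S,8S)-8-[(tert-butyldimethylsilyloxy)methyl]-7,7-dimethyl-1-oxaspiro[2.5]octan-4-yl acetate (C3 epimers) | C1OC12[C@@H](OC(C)=O)CCC(C)(C)[C@H]2CO[Si](C)(C)C(C)(C)C | intermediate
13 | (5S)-5-[(trityloxy)methyl]oxolan-2-one | O=C1CC[C@@H](COC(c2ccccc2)(c2ccccc2)c2ccccc2)O1 | starting material
14 | (3R,5S)-3-(prop-2-yn-1-yl)-5-[(trityloxy)methyl]oxolan-2-one | O=C1[C@H](CC#C)C[C@@H](COC(c2ccccc2)(c2ccccc2)c2ccccc2)O1 | intermediate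
15 | (3R,5S)-5-(hydroxymethyl)-3-(prop-2-yn-1-yl)oxolan-2-one | O=C1[C@H](CC#C)C[C@@H](CO)O1 | intermediate
16 | (2S,4R)-5-oxo-4-(prop-2-yn-1-yl)oxolane-2-carbaldehyde | O=C1[C@H](CC#C)C[C@@H](C=O)O1 | intermediate
17 | methyl (2E)-3-[(2S,4R)-5-oxo-4-(prop-2-yn-1-yl)oxolan-2-yl]prop-2-enoate | O=C1[C@H](CC#C)C[C@@H](/C=C/C(=O)OC)O1 | intermediate
18 | methyl (3R,5S)-5-hydroxy-2-oxo-6-(phenylselanyl)-3-(prop-2-yn-1-yl)cyclohexane-1-carboxylate (C1/C6 epimers) | COC(=O)C1C(=O)[C@H](CC#C)C[C@H](O)C1[Se]c2ccccc2 | intermediate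
19 | methyl (3R,5S)-5-(tert-butyldimethylsilyloxy)-2-oxo-6-(phenylselanyl)-3-(prop-2-yn-1-yl)cyclohexane-1-carboxylate (C1/C6 epimers) | COC(=O)C1C(=O)[C@H](CC#C)C[C@H](O[Si](C)(C)C(C)(C)C)C1[Se]c2ccccc2 | intermediate
20 | methyl (3S,5R)-3-(tert-butyldimethylsilyloxy)-6-oxo-5-(prop-2-yn-1-yl)cyclohex-1-ene-1-carboxylate | COC(=O)C1=C[C@@H](O[Si](C)(C)C(C)(C)C)C[C@@H](CC#C)C1=O | intermediate
21 | Giese adduct: ring-C β-keto methyl ester (C13 propargyl cis to C11–OTBS, C9–C10 bond trans to C11–OTBS) carrying ring A at C10 (C20 hydroxymethyl, C1 acetate and C5 CH2OTBS all cis; C8 epimers) | C#CC[C@@H]1C[C@H](O[Si](C)(C)C(C)(C)C)[C@H](C(C1=O)C(=O)OC)[C@]2(CO)[C@@H](OC(C)=O)CCC(C)(C)[C@H]2CO[Si](C)(C)C(C)(C)C | intermediate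
22 | spiro β-keto δ-lactone: as 21 with the C20 oxygen lactonised onto C7 (C8 epimers) | C#CC[C@@H]1C[C@H](O[Si](C)(C)C(C)(C)C)[C@@H]2C(C1=O)C(=O)OC[C@]23[C@@H](OC(C)=O)CCC(C)(C)[C@H]3CO[Si](C)(C)C(C)(C)C | intermediate
23 | 14-oxo-15-methylidene bicyclo[3.2.1]octane lactone (1-OAc, 6-OTBS, 11-OTBS; C8–C15 bond cis to C13–C16) | C1C(=C)[C@@]23C(=O)OC[C@]4([C@@H](OC(C)=O)CCC(C)(C)[C@H]4CO[Si](C)(C)C(C)(C)C)[C@@H]2[C@@H](O[Si](C)(C)C(C)(C)C)C[C@@H]1C3=O | intermediate
24 | (14S)-14-hydroxy-15-methylidene lactone (14-epi; OH syn to C9–C11–C12 bridge) | C1C(=C)[C@@]23C(=O)OC[C@]4([C@@H](OC(C)=O)CCC(C)(C)[C@H]4CO[Si](C)(C)C(C)(C)C)[C@@H]2[C@@H](O[Si](C)(C)C(C)(C)C)C[C@@H]1[C@@H]3O | intermediate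
25 | (14S)-14-hydroxy-15-oxo lactone (14-epi hydroxy ketone) | C1C(=O)[C@@]23C(=O)OC[C@]4([C@@H](OC(C)=O)CCC(C)(C)[C@H]4CO[Si](C)(C)C(C)(C)C)[C@@H]2[C@@H](O[Si](C)(C)C(C)(C)C)C[C@@H]1[C@@H]3O | intermediate
26 | (14R)-14-hydroxy-15-oxo lactone (OH syn to C15–C16 bridge, as in target) | C1C(=O)[C@@]23C(=O)OC[C@]4([C@@H](OC(C)=O)CCC(C)(C)[C@H]4CO[Si](C)(C)C(C)(C)C)[C@@H]2[C@@H](O[Si](C)(C)C(C)(C)C)C[C@@H]1[C@H]3O | intermediate
27 | 6,11-bis-O-TBS ether of the target | C=C1C(=O)[C@@]23C(=O)OC[C@]4([C@@H](OC(C)=O)CCC(C)(C)[C@H]4CO[Si](C)(C)C(C)(C)C)[C@@H]2[C@@H](O[Si](C)(C)C(C)(C)C)C[C@@H]1[C@H]3O | intermediate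
28 | CNP0225182.1 (1S,5R,8R,9S,10R,11S,13S,14R; ent-kaurane numbering) | C=C1C(=O)[C@@]23C(=O)OC[C@]4([C@@H](OC(C)=O)CCC(C)(C)[C@H]4CO)[C@@H]2[C@@H](O)C[C@@H]1[C@H]3O | target

## Summary

Total steps: 19 (steps 1–8 ring A, steps 9–13 ring C, steps 14–19 union and endgame).
Longest linear sequence: 14 steps (1–8, then 14–19).

Three steps most likely to fail:

**Step 14 (proposed new electrochemical coupling).** The hindered tertiary radical may be reduced or trapped by titanium before it adds to the β-substituted acceptor. The fallback sets out from 11 (with 20) and comes back at 22. It uses decarboxylative photoredox Giese addition of a tertiary alkyl oxalate, which is established for tertiary radicals and β-substituted cyclic acceptors. Alkene 11 is dihydroxylated (OsO4 cat., NMO) to the 1,2-diol F1. The primary hydroxyl is silylated (TESCl, imidazole) to the triethylsilyl ether F2. The tertiary alcohol is acylated with methyl chlorooxoacetate (Et3N, DMAP) to the methyl oxalate F3, and CsOH hydrolysis gives the caesium oxalate F4. Irradiation of F4 and 20 with Ir[dF(CF3)ppy]2(dtbbpy)PF6 (blue LEDs, DME/DMF, H2O) gives the C20-TES adduct F5. PPTS in MeOH removes the TES group to give 21, which lactonises with DMAP in toluene to 22.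

**Step 15 (Mn(III) ring-D closure).** The reactive conformer needs three axial substituents, and the radical may be over-oxidised or simply reduced. The fallback sets out from 22 and comes back at 23. It replaces the open-shell oxidative cyclisation by a closed-shell gold(I) Conia-ene 5-exo-dig carbocyclisation of the enol onto the π-activated alkyne (Ph3PAuNTf2, 5 mol %, CH2Cl2, rt). It gives 23 directly and makes no new compound (F0).

**Step 17 (C14 set by retro-aldol/aldol equilibration).** The open keto-aldehyde may not re-close cleanly, or the equilibrium may be less one-sided than argued. The fallback sets out from 23 and comes back at 26. It sets C14 at the reduction stage under thermodynamic single-electron control: SmI2, i-PrOH, THF, –78 °C → rt reduces the bridging ketone via the equilibrating ketyl to the more stable (14R)-alcohol F6. Ozonolysis of F6 (O3, then PPh3, no base) gives 26.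

## Further compounds

F1 | step 14 | 1,2-diol from 11: 2-acetoxy-1-hydroxy-1-(hydroxymethyl)-6-(TBS-oxymethyl)-5,5-dimethylcyclohexane (C10 epimers) | OCC1(O)[C@@H](OC(C)=O)CCC(C)(C)[C@H]1CO[Si](C)(C)C(C)(C)C
F2 | step 14 | C20 triethylsilyl ether of F1 | CC[Si](CC)(CC)OCC1(O)[C@@H](OC(C)=O)CCC(C)(C)[C@H]1CO[Si](C)(C)C(C)(C)C
F3 | step 14 | tertiary methyl oxalate of F2 | COC(=O)C(=O)OC1(CO[Si](CC)(CC)CC)[C@@H](OC(C)=O)CCC(C)(C)[C@H]1CO[Si](C)(C)C(C)(C)C
F4 | step 14 | caesium oxalate of F2 | [Cs+].[O-]C(=O)C(=O)OC1(CO[Si](CC)(CC)CC)[C@@H](OC(C)=O)CCC(C)(C)[C@H]1CO[Si](C)(C)C(C)(C)C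
F5 | step 14 | C20-O-TES ether of Giese adduct 21 | C#CC[C@@H]1C[C@H](O[Si](C)(C)C(C)(C)C)[C@H](C(C1=O)C(=O)OC)[C@]2(CO[Si](CC)(CC)CC)[C@@H](OC(C)=O)CCC(C)(C)[C@H]2CO[Si](C)(C)C(C)(C)C
F0 | step 15 | none | none
F6 | step 17 | (14R)-14-hydroxy-15-methylidene lactone | C1C(=C)[C@@]23C(=O)OC[C@]4([C@@H](OC(C)=O)CCC(C)(C)[C@H]4CO[Si](C)(C)C(C)(C)C)[C@@H]2[C@@H](O[Si](C)(C)C(C)(C)C)C[C@@H]1[C@H]3O
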